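All runs were generated by integration with made-up constants, and the scatter is random.

Start from 8.6 percentage points: this is the gap, cG minus cZ in points of the Q charged, read in alder at 20.0 h as G plus X less the Z charged.

| setting | alder | larch | maple | oak | Wednesday's | Sunday's | Monday's | Saturday's |
|---|---|---|---|---|---|---|---|---|
| Q | 0.050 M | 0.025 M | 0.10 M | 0.050 M | 0.050 M | 0.050 M | 0.050 M (fed, over 15.0 h) | 0.050 M |
| E | 4 equiv | 4 equiv | 4 equiv | 4 equiv | 4.00 equiv (fed, over 15.0 h) | 4.00 equiv | 4.00 equiv | 4.00 equiv |
| Z | 0.90 equiv | 0.90 equiv | 0.90 equiv | 1.8 equiv | 0.900 equiv | 0.900 equiv | 0.900 equiv | 0.900 equiv |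
| remark | run made earlier | run made earlier | run made earlier | run made earlier | a stirred flask in which E is dosed at a steady rate over 15.0 h without added volume, worked up at 30 h | a single well-mixed tank run continuously and read at steady state, 30 h in it on average | all but Q at the start; Q goes in evenly over 15.0 h, the run ends at 30 h | everything together in a closed stirred flask, run for 30 h |
| time |  |  |  |  | 30 h |  | 30 h | 30 h |

| run | time / h | G / % | X / % |
|---|---|---|---|
| alder | 4.00 | 66.1 | 9.0 |
| alder | 8.00 | 67.8 | 22.4 |
| alder | 10.0 | 66.7 | 26.0 |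
| alder | 15.0 | 58.4 | 37.5 |
| alder | 20.0 | 52.6 | 46.0 |
| larch | 6.00 | 57.8 | 5.5 |
| larch | 12.0 | 69.2 | 15.5 |
| larch | 20.0 | 67.3 | 25.9 |
| larch | 25.0 | 64.8 | 32.1 |
| larch | 30.0 | 60.0 | 37.4 |
| maple | 6.00 | 63.9 | 31.1 |
| maple | 12.0 | 46.7 | 49.6 |
| maple | 20.0 | 34.7 | 62.1 |
| maple | 25.0 | 29.9 | 66.7 |
| maple | 30.0 | 24.8 | 71.3 |
| oak | 2.50 | 47.9 | 8.5 |
| oak | 5.00 | 57.7 | 21.0 |
| oak | 8.00 | 54.0 | 35.8 |
| oak | 15.0 | 35.5 | 59.8 |
| oak | 30.0 | 14.3 | 81.0 |

(standard deviation of a reading: 1 percentage point)

- in percentages every species weighs as the Q in it: one J counts as two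
- the stated concentrations are those of everything mixed, before any reaction; amounts are the same in each set-up
- on the list of suspects stand: Q + E -> G; Q + Z -> D; Z + G -> X; Q + X -> J
- the feed brings no volume worth counting
- the earlier runs were made in a closed, stirred flask

- the set-up with the highest amount of G at the outlet or at the end, in percent of the Q put in ("none" if the first two lie within 2 percentage points) (Wednesday's / Sunday's / Monday's / Saturday's / none)
- amount of G at the outlet or at the end, in percent of the Q put in, Wednesday's
- amount of G at the outlet or at the end, in percent of the Q put in, Sunday's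
- amount of G at the outlet or at the end, in percent of the Q put in, Monday's
- amount of G at the outlet or at the end, in percent of the Q put in, Saturday's

Draw the alder curve first. Reckon Q's half-life from the 4.00 h reading: 1.99 h, pseudo-first-order with E in excess. So G climbs steeply. Its knee is a reading, 67.8% at 8.00 h. Then G falls.

In alder at 20.0 h, G and X read 98.6% of the Q charged together. From there, count Z + G -> X as taking one Z per G. Divide the two rates and time drops out: cG and cZ fall alike, and the gap holds. Read k3 from X between 15.0 h and 20.0 h, using mean G and mean Z: 1.27 L mol⁻¹ h⁻¹. Now ln(cG/cZ) climbs straight. Its slope is the tail slope, k3 times the gap in molar: 0.005460 h⁻¹. As cZ falls, G runs towards the gap.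

Continue the line from the alder reading at 20.0 h. My reckoning puts Saturday's at 41.4%. In Monday's, Q arrives on average 7.50 h late, so read that flask at 22.5 h on the same line: 49.2%. I do not reckon Wednesday's or Sunday's.

The forecast gives Wednesday's 45%, Sunday's 46.5%, Monday's 47% and Saturday's 43%, and its choice is none: “The top two lie within 2 points, so the answer is none.” Mine differs. It sets Monday's 2.7 points above the forecast's Sunday's, so I name Monday's.

The flasks give Wednesday's 46.3%, Sunday's 45.6%, Monday's 49.2% and Saturday's 41.7%. The best is Monday's, ahead of Wednesday's by 2.9 points, more than the margin.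

    Q + E → G (k = 5.20 × 10⁻⁴ L mol⁻¹ s⁻¹)
    Q + Z → D (k = 3.60 × 10⁻⁵ L mol⁻¹ s⁻¹)
    Z + G → X (k = 3.40 × 10⁻⁴ L mol⁻¹ s⁻¹)
    Q + X → J (k = 1.60 × 10⁻⁴ L mol⁻¹ s⁻¹)

Monday's at 30.0 h holds Q 0.224%, G 49.2%, and Z 45.0% of its own charge, a gap of 8.8 points. Leave that flask until 3.0 d. Add the tail slope times the 42.0 h extra to ln(cG/cZ), keep the gap, and G comes to 25.3%. The neighbour flask holds X 70.8% and G 25.6%.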